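At 2.7 mM of dissolved substrate, a reagent molecule in the flask reaches target with a chance of 86.0%, and from that figure I start the reckoning of whether the next run keeps its charge and its time.

solid substrate 0.010 M; reagent 1.20 equiv; time 20 min

    solid product ⇌ target, rate k1*(cs1 - [target]) while solid is left; crystals form when [target] > cs1 (cs1 = 0.12 mM, k1 = 0.846 /s)
    dissolved substrate + reagent → target (k2 = 7.32 /M/s)
    2 solid substrate → self-condensation product (k3 = 0.00290 /M/s)
    solid substrate ⇌ dissolved substrate, rate k4*(cs4 - [dissolved substrate]) while solid is left; crystals form when [dissolved substrate] > cs4 (cs4 = 2.7 mM, k4 = 1.73 /s)
    reagent → side product (k5 = 0.00321 /s)

- a species is counted by the solid substrate in it: one self-condensation product counts as two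
- amounts and yields of target count solid product too
- a doubled species enters its step squared and goes two at a time
- given per volume of solution although it is solid: solid substrate, solid product
- at the start none of the solid substrate is in solution
- what has only dissolved of solid substrate counts as not reacted
- the reaction counts as stopped when no species that holds the solid substrate changes by six tenths of a point or more over the second half of the time
- run time (flask): 20 min

- which holds at 20 min: what has brought the reaction to rest, or that it has not come to rest (for what has run out or reacted, a solid counts together with what of it has only dissolved) (the reagent has run out first / all of the solid substrate has reacted / it is still moving)
- the target standing at 20 min, as a percentage of the solid substrate charged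
- the solid product standing at 20 min, as a percentage of the solid substrate charged

I follow one reagent molecule to its fork: it meets dissolved substrate and gives target, or it decays to side product. Dividing the decay constant by the coupling constant gives h = 0.439 mM, the even-odds level: the concentration A of dissolved substrate at which both exits take reagent equally fast. At level A the chance of target is A/(A+h), so each target costs 1 + h/A of reagent.

The flask is charged with 12.0 mM of reagent. Dissolving, at 1.73 /s, is faster than the pseudo-first-order coupling at the charged reagent, at 0.0878 /s, so I hold A near solubility while solid stands. I drop self-condensation because its first half-life, 4.79 h, is far longer than the reagent's 3.6 min.

Turning 7.30 mM of substrate at that level costs 8.49 mM of reagent, which leaves 3.51 mM for the last 2.7 mM. Below solubility the cost sums to the fall in A plus h times the logarithm of start over rest. One pass, with half of h as first guess for the rest, gives 0.256 mM of dissolved substrate unreacted. So the reagent, in nominal excess, is the limiting reagent. I expect 97.4% target, and, with 0.12 mM of it staying in solution, 96.2% solid product. By decay alone 2.13% of the reagent stands at 20 min, so I keep the time, and at 97.4% target I keep the charge.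

The forecast says the reagent has run out first, with 97.4% target and 96.2% solid product, on the ground that “Dissolution is fast, so dissolved substrate stays near its solubility”.

At 20 min in the flask the reagent has run out first, with 97.3% target, 96.1% solid product, 0.023% of the reagent's charge and 2.64% dissolved substrate, against my 2.56%. A neighbour flask at the same equivalents, with 0.0025 M of solid substrate, smaller than the solubility, ends with 14.3% dissolved substrate and 80.9% solid product, both in percent of its own charge. Summing the cost through h from that neighbour's charge down to its rest gives 3.00 mM of reagent, against 3.00 mM charged.

The rate constants stand for no real mixture, and the outcome is calculated.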